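The easy step is the summer flask, which holds less J (0.19 mM) than D (0.75 mM) or G (0.30 mM).

| flask | J | D | G | remark | time |
|---|---|---|---|---|---|
| summer | 0.19 mM | 0.75 mM | 0.30 mM | run made earlier |  |
| dusk | 19 mM | 0.75 mM | 0.30 mM | run made earlier |  |
| grey | 0.15 mM | 0.750 mM | 0.300 mM |  | 4.0 min |
| teal | 0.50 mM | 0.750 mM | 0.300 mM |  | 4.0 min |
| amber | 1.5 mM | 0.750 mM | 0.300 mM |  | 4.0 min |
| red | 5.0 mM | 0.750 mM | 0.300 mM |  | 4.0 min |
| violet | 15 mM | 0.750 mM | 0.300 mM |  | 4.0 min |

| run | time / min | Z / % |
|---|---|---|
| summer | 0.833 | 20.3 |
| summer | 1.50 | 21.0 |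
| summer | 2.50 | 21.5 |
| summer | 3.00 | 21.8 |
| summer | 4.00 | 22.5 |
| dusk | 0.833 | 4.5 |
| dusk | 1.50 | 2.1 |
| dusk | 2.50 | 2.9 |
| dusk | 3.00 | 2.0 |
| dusk | 4.00 | 2.4 |

(each reading ± 1 percentage point)

- "hardly changes" means that all values lie within two and a half points (for a concentration: within two and a half percent of the largest)

1. [Z] at the end for grey, teal, amber, red, violet, in this order
2. the shape of the row from first to last (falls all the way / rises, then falls / rises all the way / falls, then rises / hardly changes)

Follow one molecule of J in the summer flask: it ends as Z or as something unmeasured. The summer readings gain 2.2 percentage points after the first one, far less than that first reading of 20.3%, so a reading at the end counts molecules that have already passed the fork.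

Call the mean of the summer readings, the chance that one J ends as Z while [D] and [G] stand near their charges, the Z share (the selectivity towards Z): 21.4%.

The first extreme is a flask with little J. If [D] and [G] stay near their charges, every molecule meets the same chance, and [Z] at the end is the Z share times the J charged. This reckoning gives 0.0321 mM for grey and 0.107 mM for teal. Amber holds more J than D, so its product, 0.321 mM, carries the line past the flasks it was drawn for.

The second extreme is the dusk flask, with far more J than D. Its readings average 2.78% of the J charged, which is a reading of 0.528 mM of Z, a level taken from a noisy run.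

As an estimate, this reckoning lets the row follow the first line until it meets that level, at a [J] of about 2.47 mM. So this reckoning puts red and violet near 0.528 mM, with a rise that then flattens.

The forecast gives 0.034 mM, 0.1 mM, 0.22 mM, 0.37 mM and 0.47 mM, lower than this reckoning at amber, and calls the row "rises all the way" because “Nothing in the data suggests a fall at high J”.

The flask gives 0.0318 mM, 0.107 mM, 0.314 mM, 0.638 mM and 0.569 mM: the row rises, then falls, turning at a [J] of 6.7 mM.

    E → X (k = 46.0 s⁻¹)
    J + Z → Q (k = 2.20 L mol⁻¹ s⁻¹)
    D + E → Z (k = 28000 L mol⁻¹ s⁻¹)
    J → E (k = 0.100 s⁻¹)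
    G + E → L (k = 1.10 × 10⁵ L mol⁻¹ s⁻¹)

 For amber, the Z share times the charge is 0.321 mM, against 0.314 mM in the flask. For red, the same product is 1.07 mM, against 0.638 mM in the flask, and red ends with G at 0.00750% of its charge.

The numbers in the tables are calculated from invented constants, noise included.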